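Once a run has gone flat, target and side product between them hold the charge: the last readings of amber, ochre and grey add to 100%, 99.8% and 100%. So for a new flask the question is how the charge divides.

| flask | starting material | catalyst | remark | time |
|---|---|---|---|---|
| amber | 0.55 M | 10 mol% | run made earlier |  |
| ochre | 2.2 M | 10 mol% | run made earlier |  |
| grey | 1.1 M | 5 mol% | run made earlier |  |
| flask | 1.1 M | 10 mol% |  | 15 min |

- amber (time / min: target / %, side product / %): 0.667: 26.5, 57.6; 1.50: 30.6, 67.4; 4.00: 30.6, 68.4; 10.0: 31.7, 68.5
- ochre (time / min: target / %, side product / %): 2.50: 65.3, 35.4; 5.00: 64.4, 35.0; 6.00: 65.0, 36.2; 10.0: 64.5, 35.3
- grey (time / min: target / %, side product / %): 0.667: 25.8, 57.3; 1.50: 30.9, 66.7; 4.00: 32.3, 68.7; 10.0: 31.3, 69.0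

(each reading ± 0.5 percentage points)

- the numbers in the tables scatter with a standard deviation of 0.5 percentage points
- the reaction counts as stopped when no species that holds the starting material changes by six tenths of a point or more over the second half of the time

1. the state of affairs at 15 min: stopped, and by what, or still going (forward and back rates have come level / all of the starting material has reacted / no working catalyst is left / it is still moving)
2. how much target there is at 15 min, in percent of the starting material charged
3. how much side product there is at 15 min, in percent of the starting material charged

Take the split (the selectivity factor) as target over side product in the last two readings of a run. Amber and grey hold the same catalyst level, 0.0550 M and 0.0550 M, at different starting material, and their splits read 0.455 and 0.462. So you follow the catalyst level. The flask holds 0.110 M, between those and ochre's 0.220 M, which puts its target above amber's 31.7% and below ochre's 64.5%.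

To tighten this bracket, go to logarithms. Ochre's split reads 1.81. From amber to ochre the base-ten logarithm of the split rises by 0.600 and that of the catalyst level by 0.602, so the split follows the first power of the catalyst level. The flask, at twice amber's level and half ochre's, stands midway in logarithms. Taken there, the even-split catalyst level 0.121 M, the catalyst level over the split, marks where target and side product take equal fractions of the charge. The target's fraction is then the catalyst level over the sum of that level and the even-split level: 47.6% for the flask. Grey's reading of the even-split level, 0.119 M, and ochre's, 0.121 M, narrow the bracket to 47.5% to 48.0%. Amber's sum already reads 99.0% at 4.00 min, so I expect the flask to stand with its starting material used up.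

The forecast says all of the starting material has reacted, with 47.7% target and 52.3% side product, inside the bracket, holding that “the target path has one extra order in catalyst”.

The flask gives 47.8% target and 52.2% side product, also inside the bracket: all of the starting material has reacted.

    starting material → side product (k = 0.0313 s⁻¹)
    starting material + catalyst → catalyst + target (k = 0.261 L mol⁻¹ s⁻¹)

Starting material is down to 0.451% at 1.50 min, and target still stands at 47.8% at 150 min. The flask's catalyst level lies below the even-split level, and the flask ended with 52.2% side product against 47.8% target. A neighbouring flask with 2.8 M of starting material at the same loading holds 0.280 M of catalyst, above the even-split level, which gives 69.8% target; it ended with 70.0% target.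

(Readings and results were generated by integration from invented constants, and the scatter is random.)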